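The numbers in the tables stem from a simulated flask for an exercise, and the scatter is random.

Watch the substrate level against one number while the feed runs.

| flask | substrate | partner | free catalyst | remark | time |
|---|---|---|---|---|---|
| Saturday's | 0.051 M | 0.102 M | 5.1 mM | run made earlier |  |
| Tuesday's | 0.051 M | 0.102 M | 10 mM | run made earlier |  |
| east | 0.051 M (fed, over 20 s) | 0.102 M | 5.1 mM | all else is in the flask from the start; the feed brings no volume worth counting | 5.0 min |
| south-east | 0.051 M (fed, over 3.0 min) | 0.102 M | 5.1 mM | all else is in the flask from the start; the feed brings no volume worth counting | 5.0 min |
| north-east | 0.051 M | 0.102 M (fed, over 3.0 min) | 5.1 mM | all else is in the flask from the start; the feed brings no volume worth counting | 5.0 min |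
| west | 0.051 M | 0.102 M | 5.1 mM | everything together at the start | 5.0 min |

- Saturday's (time / min: homo dimer / %, product / %): 0.250: 68.4, 8.7; 0.833: 78.3, 16.5; 1.33: 79.6, 17.9; 2.00: 79.8, 19.1; 3.00: 79.2, 20.1; 4.00: 79.9, 20.2; 5.00: 79.4, 20.8
- Tuesday's (time / s: homo dimer / %, product / %): 10.0: 59.7, 9.8; 12.0: 62.7, 11.9; 20.0: 68.9, 16.0; 25.0: 70.7, 17.8; 30.0: 71.7, 19.0

(readings scatter by 0.3 percentage points)

1. the flask that comes out highest in amount of homo dimer, in percent of the substrate charged; "all alike" if 1.5 percentage points covers them all (east / south-east / north-east / west / all alike)
2. amount of homo dimer at the end, in percent of the substrate charged, east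
3. amount of homo dimer at the end, in percent of the substrate charged, south-east
4. amount of homo dimer at the end, in percent of the substrate charged, north-east
5. amount of homo dimer at the end, in percent of the substrate charged, west

- a species is counted by the substrate in it: one homo dimer counts as two

1. In Saturday's run I counted as substrate whatever was neither homo dimer nor product: 22.9% at 0.250 min and 5.20% at 0.833 min.
2. Between those readings product gained 0.788 of what homo dimer gained. I took that ratio as c_x/c(substrate) and replaced the curve by its plain mean, which gave 5.65 mM. This c_x is the crossover level, the c(substrate) at which product and homo dimer take substrate equally fast. It is a selectivity factor in concentration form: product's share of the substrate used is c_x/(c_x + c(substrate)).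
3. As a second way I integrated that share from the second reading to the end, which predicted a product gain of 4.26%. The last product reading, which had not gone into c_x, gave a gain of 4.3 percentage points, so the two ways agreed.
4. From the charge, the same integral gave 25.5% against 20.8%, a gap of 4.7 points. Up to the first reading it gave 13.1% against 8.7%, a gap of 4.4 points. So the integral cheated before 0.250 min, where product stood lower than it claimed.
5. The same interval of Saturday's run gave the pace τ: 46.9 s, the pseudo-first-order time of substrate at low level.
6. For south-east I set the feed equal to consumption, c(substrate)(c(substrate) + c_x)/(c_x τ). That gave a steady level of 6.28 mM and, at that level, a homo dimer share of 52.7% of the substrate used.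
7. The forecast named north-east, with east 75%, south-east 57%, north-east 94% and west 79.5%: “the slow feed holds s near 0.12, giving about 43% product and 57% dimer”. My share at the steady level in south-east lay lower than its 57% for the end.
8. The flasks gave east 74.3%, south-east 56.4%, north-east 89.4% and west 79.6%. North-east came out highest, as the forecast said, and each of the forecast's figures stood within tolerance. North-east, with the partner fed, stood above west, and south-east, with the substrate fed over 3.0 min, stood below west.

    partner + free catalyst ⇌ catalyst intermediate A (K = 20.0 M⁻¹, k = 8.60 M⁻¹ s⁻¹)
    substrate + catalyst intermediate A → catalyst intermediate B (k = 17.0 M⁻¹ s⁻¹)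
    catalyst intermediate B → free catalyst + product (k = 1.00 s⁻¹)
    2 substrate → homo dimer (k = 1.90 M⁻¹ s⁻¹)
    2 catalyst intermediate A ⇌ resting dimer, settled at all times (K = 1700 M⁻¹)

The neighbour of south-east was charged 0.020 M of substrate, with the other charges and the time held. Catalyst intermediate A stood at 19.9% there and 19.7% in south-east at 5.00 min, and I kept c_x and τ. The feed balance then gave a level of 3.29 mM and a homo dimer share of 36.8%, lower than south-east's. That flask gave 39.5% homo dimer and 59.1% product, with 1.36% substrate left.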